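All runs stem from a simulated flask from invented constants, noise included.

4 questions stand on this flask, and one count serves them: how many times each charge of free catalyst turns over before it stops.

common to all: starting material 0.050 M; temperature 110 °C

| flask | second substrate | partner | capture agent | free catalyst | remark | time |
|---|---|---|---|---|---|---|
| south | 0.050 M | 0.060 M | 0.015 M | 5 mM | the very flask that is asked about, followed so far |  |
| south-west | 0.050 M | 0.060 M | 0.015 M | 7.5 mM | run made earlier |  |
| flask | 0.0500 M | 0.0600 M | 0.0150 M | 5.0 mM |  | 12 h |

| run | time / min | target / % | starting material / % |
|---|---|---|---|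
| south | 60.0 | 36.7 | 53.3 |
| south | 120 | 39.8 | 51.2 |
| south | 300 | 40.5 | 49.9 |
| south | 720 | 39.2 | 51.5 |
| south-west | 8.00 | 23.0 | 67.3 |
| south-west | 15.0 | 30.6 | 58.1 |
| south-west | 20.0 | 34.9 | 52.0 |
| south-west | 30.0 | 40.9 | 47.4 |

(standard deviation of a reading: 1 percentage point)

- target, in percent of the starting material first charged, at 12 h
- what to do for the largest gain in target; "none" if nothing gains more than 2 percentage points (green / teal / red / amber / blue / none)
- target present, with what was taken out counted in, in percent of the starting material first charged, after green
- target present, with what was taken out counted in, in percent of the starting material first charged, after red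

- green: at 12 h add free catalyst, 50.0 % of the amount charged, then wait 12 h
- teal: at 12 h raise the temperature by 10 K, then wait 12 h
- red: at 12 h add partner, 100 % of the amount charged, then wait 12 h
- amber: at 12 h take out 90 % of the target then present, then wait 12 h
- blue: change nothing and wait 12 h more

- target taken out counts as made
- the analysis behind the earlier runs scatters by 1 percentage point, standard deviation
- the earlier runs do not show what temperature does; that part of a forecast is a guess
- additions bring no volume worth counting

The south run is the asked flask itself, and its target reads flat from 120 min on, so my figure for 12 h is the mean of its last 3 readings, 39.8 %.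

But a flat line could be an equilibrium, which is the first objection. An equilibrium does not move with the catalyst charge, yet the south-west run, with 7.5 mM of free catalyst, reads 47.4 % of starting material at 30.0 min, less than any late south reading, and its target rose 6 percentage points over its last 10.0 min. So I read the south stop as a dying catalyst, and the quantity to carry is the turnover number, target made per free catalyst charged:

N = 39.8 % × 0.050 M / 5.0 mM = 3.98

Green adds 2.50 mM of free catalyst, which at that count would bring 20 points. The objection is that new catalyst meets a used flask. If one partner goes per target, the partner left is at most this share of its charge: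

(0.0600 M − 39.8 % × 0.050 M) / 0.0600 M = 0.668

Scaling the turnovers by that share, as a guess, gives:

gain = 3.98 × 0.668 × 2.50 mM / 0.050 M = 13 points

So I expect about 52.8 % after green. Red should give 39.8 % again: on that count up to 0.668 of the partner charge stood in the south flask while its target stayed flat. Amber and blue add no catalyst, and the effect of heat is a guess, so green is my choice.

The forecast says 39.9 %, green, 44.8 % after green and 40 % after red, so it agrees with me except on the figure after green, where it stands lower. It reads the stop as a titration: “So a by-product seems to fill the capture agent, then kill the catalyst one-for-one.”

The flask gives 39.4 %, green with a gain of 11 points, 50.5 % after green and 39.4 % after red.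

    starting material + free catalyst ⇌ catalyst intermediate A (K = 55.0 L mol⁻¹, k = 1.60 L mol⁻¹ s⁻¹, Ea = 45.0 kJ mol⁻¹, ΔH = −29.0 kJ mol⁻¹)
    partner + catalyst intermediate A → free catalyst + target (k = 0.190 L mol⁻¹ s⁻¹, Ea = 62.0 kJ mol⁻¹)
    partner + catalyst intermediate B → free catalyst + second product (k = 0.220 L mol⁻¹ s⁻¹, Ea = 82.0 kJ mol⁻¹)
    catalyst intermediate A + capture agent → trapped intermediate (k = 0.150 L mol⁻¹ s⁻¹, Ea = 76.0 kJ mol⁻¹)
    second substrate + free catalyst ⇌ catalyst intermediate B (K = 42.0 L mol⁻¹, k = 0.940 L mol⁻¹ s⁻¹, Ea = 55.0 kJ mol⁻¹, ΔH = −19.0 kJ mol⁻¹)
    (constants at 110 °C)

While free catalyst was there, starting material fed catalyst intermediate A, which partner turned into target and capture agent took away as trapped intermediate, and half of the turnover to target was done by 10.7 min. At 72.0 min trapped intermediate held 94.3 % of the catalyst and at 720 min 100 %, with 36.6 % of the partner left. After green the added catalyst earned 2.22 turnovers to target, fewer than the 3.98 I read for the first charge. The neighbour with 0.037 M of capture agent ended at 18.6 % of target, which is 1.86 turnovers.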